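The α-methylene-γ-lactone is disconnected at two bonds, O–C2 and C15–C1 (cembrane numbering: C1 and C2 are the ring-fusion carbons, C6 carries the acetate, C15–C17 are the acrylate carbons). What remains is a lactone-free fourteen-membered (1E,3E)-diene and 2-bromoacrylic acid. One palladium-catalysed diene heteroannulation joins them: the vinylpalladium species adds to C1, and the C2–C3–C4 allylpalladium so formed is captured at C2 by the carboxylate oxygen, which closes the lactone ring and sets both ring-fusion centres. The step exploits that the lactone O–CH (C2) is allylic to the C3=C4 alkene of the carbocycle. The diene ring is assembled from geranyl acetate by a carboalumination/Negishi macrocyclisation.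

Key step: step 8

Remark: cembrane numbering of the target is used for all ring compounds, and (R)-TRIP is assumed to give the (R)-carbinol in step 6 by analogy with aryl and alkenyl aldehydes; the antipodal catalyst is used if the sense proves opposite.

Step 1
Reactants: 1 geranyl acetate
Product: 2 (2E,6E)-8-hydroxy-3,7-dimethylocta-2,6-dien-1-yl acetate
Conditions: SeO2 (0.3 equiv), t-BuOOH (3 equiv), salicylic acid (0.1 equiv), CH2Cl2, rt
Reagents that add atoms: tert-butyl hydroperoxide, CC(C)(C)OO (terminal oxygen source); selenium dioxide, O=[Se]=O (catalytic oxygen carrier)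
Why: Selenium dioxide allylic oxidation (ene reaction followed by [2,3]-sigmatropic shift, Riley oxidation with t-BuOOH as reoxidant) should hydroxylate the (E)-methyl group of the electron-richer terminal alkene with retention of the E geometry, the alkene next to the acetate being deactivated.

Step 2
Reactants: 2 (2E,6E)-8-hydroxy-3,7-dimethylocta-2,6-dien-1-yl acetate
Product: 3 (2E,6E)-8-bromo-3,7-dimethylocta-2,6-dien-1-yl acetate
Conditions: CBr4, PPh3, CH2Cl2, 0 °C
Reagents that add atoms: carbon tetrabromide, BrC(Br)(Br)Br
Why: Appel reaction: the alkoxyphosphonium ion of the primary allylic alcohol is displaced by bromide in an SN2 process that leaves the alkene geometry and the acetate untouched.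

Step 3
Reactants: 3 (2E,6E)-8-bromo-3,7-dimethylocta-2,6-dien-1-yl acetate; 4 1-(trimethylsilyl)propyne
Product: 7 (2E,6E)-3,7-dimethylundeca-2,6-dien-10-yn-1-ol, via lithiated silylpropyne 5 (not isolated), via silyl enyne acetate 6 (not isolated)
Conditions: 4, n-BuLi, THF, −78 to −20 °C; then 3, −78 °C; then MeOH, K2CO3, rt
Reagents that add atoms: none
Why: The silyl group steers the lithiated propyne to react at its propargylic carbon in an SN2 alkylation of the primary allylic bromide, and base-catalysed methanolysis then removes the acetate (transesterification) and the C-silyl group in the same flask, so any acetate cleaved by excess organolithium converges on the same alcohol.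

Step 4
Reactants: 7 (2E,6E)-3,7-dimethylundeca-2,6-dien-10-yn-1-ol
Product: 9 (2E,6E,10E)-11-iodo-3,7-dimethylundeca-2,6,10-trien-1-ol, via alkenylzirconocene 8 (not isolated)
Conditions: Cp2Zr(H)Cl (2.3 equiv), THF, rt, dark; then I2, 0 °C
Reagents that add atoms: iodine, II
Why: Schwartz hydrozirconation adds Zr–H syn and anti-Markovnikov to the terminal alkyne (the hydroxyl consumes one equivalent as the zirconium alkoxide and the trisubstituted alkenes are inert), and iodinolysis of the C–Zr bond with retention gives the (E)-vinyl iodide.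

Step 5
Reactants: 9 (2E,6E,10E)-11-iodo-3,7-dimethylundeca-2,6,10-trien-1-ol
Product: 10 (2E,6E,10E)-11-iodo-3,7-dimethylundeca-2,6,10-trienal
Conditions: activated MnO2 (15 equiv), CH2Cl2, rt
Reagents that add atoms: none
Why: Manganese dioxide oxidation is selective for the allylic alcohol and should give the (E)-enal without isomerisation or loss of the vinyl iodide.

Step 6
Reactants: 10 (2E,6E,10E)-11-iodo-3,7-dimethylundeca-2,6,10-trienal; 11 allenylboronic acid pinacol ester
Product: 12 (4R,5E,9E,13E)-14-iodo-6,10-dimethyltetradeca-5,9,13-trien-1-yn-4-ol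
Conditions: (R)-TRIP (3,3′-bis(2,4,6-triisopropylphenyl)-1,1′-binaphthyl-2,2′-diyl hydrogen phosphate, 10 mol %), 4 Å MS, toluene, 0 °C; aqueous work-up
Reagents that add atoms: none
Why: Chiral phosphoric acid-catalysed propargylation: the allenylboronate adds through a closed six-membered SE2′ transition state in which the phosphate binds the boronate oxygen and the formyl hydrogen, the 2,4,6-triisopropylphenyl groups shielding one enal face so that 1,2-addition sets the C6 carbinol centre as R.

Step 7
Reactants: 12 (4R,5E,9E,13E)-14-iodo-6,10-dimethyltetradeca-5,9,13-trien-1-yn-4-ol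
Product: 14 (1R,2E,6E,10E,12E)-3,7,13-trimethylcyclotetradeca-2,6,10,12-tetraen-1-ol, via alkenylalane 13 (not isolated)
Conditions: AlMe3 (3.5 equiv), Cp2ZrCl2 (0.5 equiv), CH2Cl2, 0 °C to rt; volatiles removed; then slow addition to Pd(PPh3)4 (10 mol %), ZnCl2 (0.3 equiv), THF, 0.002 M, 40 °C
Reagents that add atoms: trimethylaluminium, C[Al](C)C
Why: Zirconium-catalysed carboalumination (Negishi) adds methyl and aluminium syn to the terminal alkyne with aluminium at the terminus, assisted by the neighbouring aluminium alkoxide, and the resulting (E)-alkenylalane is joined to the (E)-vinyl iodide by a palladium-catalysed Negishi alkenyl–alkenyl coupling under high dilution, with retention of both alkene geometries and no effect on the C6 centre.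

Step 8
Reactants: 14 (1R,2E,6E,10E,12E)-3,7,13-trimethylcyclotetradeca-2,6,10,12-tetraen-1-ol; 15 2-bromoacrylic acid
Product: 16 (1R,2S,6R,3E,7E,11E)-6-hydroxycembra-3,7,11,15(17)-tetraen-16,2-olide
Conditions: 15 (2 equiv, in portions), Pd(OAc)2 (5 mol %), Fe(C5H4P(t-Bu)2)2 (1,1′-bis(di-tert-butylphosphino)ferrocene, 5 mol %), Na2CO3 (2.5 equiv), n-Bu4NCl (1 equiv), DMF, 60 °C
Reagents that add atoms: none
Why: Zerovalent palladium inserts into the C–Br bond of 15, and the α-carboxyvinylpalladium species adds syn across C1=C2 of the diene with C15 bonding to C1, which gives a C2–C3–C4 η3-allylpalladium carboxylate; the tethered carboxylate oxygen then bonds to C2 on the face that carries the metal and releases zerovalent palladium. The closest known reaction is the Larock heteroannulation of 1,3-dienes by α-haloacrylic acids and other vinylic or aryl halides that carry an O–H nucleophile, here applied to a macrocyclic internal diene. The lactone ring closes by 5-exo attack of oxygen on the C2 terminus of the allyl unit, which is preferred over seven-ring closure at the fully substituted C4. C1 is set by the diene face that undergoes carbopalladation, expected to be the peripheral face of the ring conformer that places the C6 hydroxyl outwards, and C2 follows from C1 because the overall syn addition of carbon and oxygen across the E alkene (the same course that gives cis-fused products from cyclic dienes) translates into the trans ring fusion. The step needs reaction at the conjugated diene and not at the isolated trisubstituted alkenes (secured by the far faster insertion of 1,3-dienes), attack at the less substituted terminus C1 and not at C4, and retention of the E geometry at C3=C4, which the syn-allyl complex derived from the s-trans diene should keep because oxygen capture outruns syn/anti exchange. The free C6 hydroxyl is kept on purpose, since an allylic acetate could be ionised by zerovalent palladium.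

Step 9
Reactants: 16 (1R,2S,6R,3E,7E,11E)-6-hydroxycembra-3,7,11,15(17)-tetraen-16,2-olide
Product: 17 (1R,2S,6R,3E,7E,11E)-6-acetoxycembra-3,7,11,15(17)-tetraen-16,2-olide (CNP0206931.1)
Conditions: Ac2O, pyridine, DMAP (cat.), CH2Cl2, 0 °C
Reagents that add atoms: acetic anhydride, CC(=O)OC(C)=O
Why: DMAP-catalysed acylation of the secondary allylic alcohol proceeds with retention at C6 and leaves the α-methylene lactone untouched.

Compound list
1 | geranyl acetate, (2E)-3,7-dimethylocta-2,6-dien-1-yl acetate | CC(C)=CCC/C(C)=C/COC(C)=O | starting material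
2 | (2E,6E)-8-hydroxy-3,7-dimethylocta-2,6-dien-1-yl acetate | OC/C(C)=C/CC/C(C)=C/COC(C)=O | intermediate
3 | (2E,6E)-8-bromo-3,7-dimethylocta-2,6-dien-1-yl acetate | BrC/C(C)=C/CC/C(C)=C/COC(C)=O | intermediate
4 | 1-(trimethylsilyl)propyne | CC#C[Si](C)(C)C | starting material
5 | [3-(trimethylsilyl)prop-2-yn-1-yl]lithium | [Li]CC#C[Si](C)(C)C | intermediate (not isolated)
6 | (2E,6E)-3,7-dimethyl-11-(trimethylsilyl)undeca-2,6-dien-10-yn-1-yl acetate | C[Si](C)(C)C#CCC/C(C)=C/CC/C(C)=C/COC(C)=O | intermediate (not isolated)
7 | (2E,6E)-3,7-dimethylundeca-2,6-dien-10-yn-1-ol | C#CCC/C(C)=C/CC/C(C)=C/CO | intermediate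
8 | (E)-alkenylzirconocene chloride of 7, hydroxyl bound as zirconium alkoxide | Cl[Zr](C1C=CC=C1)(C1C=CC=C1)OC/C=C(C)/CC/C=C(C)/CC/C=C/[Zr](Cl)(C1C=CC=C1)C1C=CC=C1 | intermediate (not isolated)
9 | (2E,6E,10E)-11-iodo-3,7-dimethylundeca-2,6,10-trien-1-ol | OC/C=C(C)/CC/C=C(C)/CC/C=C/I | intermediate
10 | (2E,6E,10E)-11-iodo-3,7-dimethylundeca-2,6,10-trienal | O=C/C=C(C)/CC/C=C(C)/CC/C=C/I | intermediate
11 | allenylboronic acid pinacol ester, 4,4,5,5-tetramethyl-2-(propa-1,2-dien-1-yl)-1,3,2-dioxaborolane | C=C=CB1OC(C)(C)C(C)(C)O1 | starting material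
12 | (4R,5E,9E,13E)-14-iodo-6,10-dimethyltetradeca-5,9,13-trien-1-yn-4-ol | C#CC[C@@H](O)/C=C(\C)CC/C=C(\C)CC/C=C/I | intermediate
13 | (E)-alkenyl(dimethyl)alane from 12 (methyl on the former internal alkyne carbon, hydroxyl as dimethylaluminium alkoxide) | C[Al](C)/C=C(\C)C[C@@H](O[Al](C)C)/C=C(\C)CC/C=C(\C)CC/C=C/I | intermediate (not isolated)
14 | (1R,2E,6E,10E,12E)-3,7,13-trimethylcyclotetradeca-2,6,10,12-tetraen-1-ol | C1/C=C(\C)CC/C=C/C=C(\C)C[C@@H](O)/C=C(\C)C1 | intermediate
15 | 2-bromoacrylic acid | C=C(Br)C(=O)O | starting material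
16 | (1R,2S,6R,3E,7E,11E)-6-hydroxycembra-3,7,11,15(17)-tetraen-16,2-olide (trans-fused α-methylene-γ-lactone, H-1 and H-2 anti) | C=C1C(=O)O[C@H]2/C=C(\C)C[C@@H](O)/C=C(\C)CC/C=C(\C)CC[C@H]12 | intermediate
17 | (1R,2S,6R,3E,7E,11E)-6-acetoxycembra-3,7,11,15(17)-tetraen-16,2-olide, CNP0206931.1 | C=C1C(=O)O[C@H]2/C=C(\C)C[C@@H](OC(C)=O)/C=C(\C)CC/C=C(\C)CC[C@H]12 | target

Total step count: 9. Longest linear sequence: 9 steps (from geranyl acetate 1).

Steps most likely to fail

1. Step 8. The diene face that undergoes carbopalladation is controlled only remotely by the C6 centre, so addition may occur on the wrong face. Rotation about C1–C2 in the allyl intermediate before C–O bond formation, or β-hydride loss to a triene, may also erode the outcome. The fallback sets out from aldehyde 10 and comes back to the route at target 17; it sets C6 with the opposite configuration and corrects it at the end. Propargylation of 10 with 11 under (S)-TRIP catalysis should give (4S,5E,9E,13E)-14-iodo-6,10-dimethyltetradeca-5,9,13-trien-1-yn-4-ol F1. Carboalumination to the (4S)-alkenylalane F2 and Negishi ring closure as in step 7 should give (1S,2E,6E,10E,12E)-3,7,13-trimethylcyclotetradeca-2,6,10,12-tetraen-1-ol F3. Annulation with 15 as in step 8, now with the mirror-image face preference, should give (1R,2S,6S)-6-hydroxycembra-3,7,11,15(17)-tetraen-16,2-olide F4. Mitsunobu esterification with acetic acid (PPh3, DIAD, toluene, 0 °C) then inverts C6 and installs the acetate in one operation, giving 17.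

2. Step 7. Intermolecular coupling (oligomerisation) may outrun ring closure, transmetalation of the alkoxide-chelated alane may be slow, and residual AlMe3 may transfer methyl to the vinyl iodide. The fallback sets out from 12 and comes back at 14. After carboalumination to 13, the alane is quenched with 2-isopropoxy-4,4,5,5-tetramethyl-1,3,2-dioxaborolane to give the isolable (1E,4R,5E,9E,13E)-14-iodo-2,6,10-trimethyl-1-(4,4,5,5-tetramethyl-1,3,2-dioxaborolan-2-yl)tetradeca-1,5,9,13-tetraen-4-ol F5. This purified bifunctional compound is then closed by Suzuki–Miyaura macrocyclisation (PdCl2(dppf), Cs2CO3, THF/H2O, 0.002 M, 50 °C) to 14.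

3. Step 6. Enantiofacial discrimination may be weak for a β,β-disubstituted enal, and some allenyl transfer may compete. The fallback sets out from 10 and comes back at 12. Barbier addition (propargyl bromide, Zn, THF/aq. NH4Cl) should give racemic (5E,9E,13E)-14-iodo-6,10-dimethyltetradeca-5,9,13-trien-1-yn-4-ol F6. Lipase-catalysed kinetic resolution (Candida antarctica lipase B, vinyl acetate, hexane, rt) should acylate the (4R)-enantiomer to (4R,5E,9E,13E)-14-iodo-6,10-dimethyltetradeca-5,9,13-trien-1-yn-4-yl acetate F7, which is separated from the unreacted (4S)-alcohol. Methanolysis (K2CO3, MeOH) then gives 12.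

Further compounds
F1 | step 8 | (4S,5E,9E,13E)-14-iodo-6,10-dimethyltetradeca-5,9,13-trien-1-yn-4-ol | C#CC[C@H](O)/C=C(\C)CC/C=C(\C)CC/C=C/I
F2 | step 8 | (4S)-(E)-alkenyl(dimethyl)alane from F1, hydroxyl as dimethylaluminium alkoxide (not isolated) | C[Al](C)/C=C(\C)C[C@H](O[Al](C)C)/C=C(\C)CC/C=C(\C)CC/C=C/I
F3 | step 8 | (1S,2E,6E,10E,12E)-3,7,13-trimethylcyclotetradeca-2,6,10,12-tetraen-1-ol | C1/C=C(\C)CC/C=C/C=C(\C)C[C@H](O)/C=C(\C)C1
F4 | step 8 | (1R,2S,6S,3E,7E,11E)-6-hydroxycembra-3,7,11,15(17)-tetraen-16,2-olide | C=C1C(=O)O[C@H]2/C=C(\C)C[C@H](O)/C=C(\C)CC/C=C(\C)CC[C@H]12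
F5 | step 7 | (1E,4R,5E,9E,13E)-14-iodo-2,6,10-trimethyl-1-(4,4,5,5-tetramethyl-1,3,2-dioxaborolan-2-yl)tetradeca-1,5,9,13-tetraen-4-ol | CC1(C)OB(/C=C(\C)C[C@@H](O)/C=C(\C)CC/C=C(\C)CC/C=C/I)OC1(C)C
F6 | step 6 | racemic (5E,9E,13E)-14-iodo-6,10-dimethyltetradeca-5,9,13-trien-1-yn-4-ol | C#CCC(O)/C=C(\C)CC/C=C(\C)CC/C=C/I
F7 | step 6 | (4R,5E,9E,13E)-14-iodo-6,10-dimethyltetradeca-5,9,13-trien-1-yn-4-yl acetate | C#CC[C@@H](OC(C)=O)/C=C(\C)CC/C=C(\C)CC/C=C/I
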